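# Proposed synthesis of CNP0326301.1 by Ramberg–Bäcklund ring contraction of a chiral thiolane dioxide

## Analysis of the target

The target (29) is a naphthazarin: ring A is the dihydroxybenzene ring and ring B the quinone ring. C2 of ring B carries a cyclobutane (ring C) joined through C1'. C1' is fully substituted: it bears the angelate oxygen, the quinone carbon, the gem-dimethyl carbon C2' and the methylene C4'; C3' and C4' are plain methylenes. C1' is the only stereocentre and is R. No second centre exists from which it could be relayed, so it must come from a reagent or catalyst; the Z double bond of the angelate is the second stereo-element to keep. The sensitive groups are the naphthazarin (redox-active, chelating, destroyed by strong bases and nucleophiles), the angelate (isomerises to the tiglate with acid, nucleophilic catalysts or heat) and the tertiary cyclobutyl ester, whose ionisation would scramble C1' and open cyclobutyl–cyclopropylcarbinyl rearrangements. The difficulty lies in a four-membered ring with two adjacent fully substituted carbons, one an oxygenated stereocentre, together with late acylation of a very hindered tertiary alcohol and late unmasking of the naphthazarin. The strategy rests on the C3'–C4' bond: it joins two unsubstituted methylenes, each flanked by a carbon without hydrogen (C2' and C1'). That bond can be made last by excising a sulfonyl bridge between C3' and C4' from a five-membered sulfone, and the α-halosulfone involved has no 1,2-elimination open to it. The congested C1'–C2' bond and the stereocentre then become problems of an open-chain molecule.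

## Retrosynthetic reasoning

**Naphthazarin to tetramethyl ether (29 to 26).** The four O–methyl bonds are cut first. A free naphthazarin cannot pass through aryllithium, hydride, sulfonyl carbanion and alkoxide chemistry, whereas the tetramethyl ether 26 is an ordinary electron-rich arene. The forward reaction has to oxidise one ring to the quinone and dealkylate the two remaining peri methoxy groups without ionising the tertiary ester or isomerising the Z olefin. Which ring is oxidised does not matter: the regioisomeric quinones 27 and 28 both end as 29, because the naphthazarin tautomers are one compound.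

**Ester (26 to 23 and 24).** The acyl–oxygen bond is cut, not the C1'–O bond, so the configured C–O bond is never broken and no cation at C1' is needed. The cut comes late because the angelate would not survive carbanions, hydroxide, hydride or fluoride. The forward reaction has to acylate the tertiary alkoxide of cyclobutanol 23 with angelic acid 24 without Z to E isomerisation.

**Cyclobutanol to cyclobutene (23 to 22 to 21).** The silyl ether 22 is the protected form, and its C3'–C4' single bond is traced to the double bond of cyclobutene 21. The forward reduction has to be metal-free, acid-free and prompt, since 21 is a donor-substituted cyclobutene that can open thermally to a diene.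

**Key disconnection (21 to 18).** The C3'–C4' bond is cut and a sulfonyl group is inserted, giving the thiolane 1,1-dioxide 18. This is the only ring bond between two unfunctionalised carbons. Cutting C1'–C2' or C1'–C4' would instead require the stereocentre to be formed during a strained ring closure. What is gained is that the strain is introduced in a final, irreversible extrusion from an unstrained five-membered ring, while C1' (no hydrogen, not α to sulfur) stays untouched. The forward reaction has to halogenate only α to the sulfone, close the episulfone and expel the sulfonyl bridge without β-elimination of the silyl ether. A triethylsilyl ether is chosen over a bulkier silyl group because the carbinol sits between a quaternary carbon and an ortho-substituted aryl group; it must still go on with a silyl triflate and come off with fluoride.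

**Sulfone ring (18 to 17 to 15 to 12 to 11).** The O–Si bond, the two S=O bonds and the two C–S bonds are removed in turn, leading through hydroxy sulfone 17 and thiolane 15 to dimesylate 12 and triol 11. Both electrophilic carbons are neopentyl-type. The forward reaction therefore relies on the epoxide 13 for the carbon next to C1' and on an intramolecular five-membered closure of thiolate 14 for the carbon next to C2'.

**Open-chain stereocentre (11 to 10 to 7 and 8).** The triol is the reduced form of hydroxy diester 10. Cutting C1'–C2' in 10 gives aryl keto ester 7 and ketene acetal 8. The most congested bond of the target is thus formed between two sp2 carbons, where hindrance costs least. The 1,2-dicarbonyl unit of 7 offers a two-point binding site for a chiral Lewis acid, which has to deliver 8 to the si face of the ketone. The two ester carbons of 10 become C4' and C3'.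

**Arene (7 to 4 and 5, then 3 and 1).** The aryl–C1' bond is cut to aryllithium 6, made from bromide 4, and dimethyl oxalate 5. Bromide 4 comes from tetramethyl ether 3, which is the reductively methylated form of naphthazarin 1.

## Alternatives that were turned down

**Alternative 1: aryne plus furan.** Ring B is disconnected at C1–C8a and C4–C4a. In the forward sense the symmetric aryne released from 2-bromo-1,4-dimethoxybenzene A3 by a hindered lithium amide adds across the diene of the 3-furyl cyclobutyl silyl ether A2. The product is the oxygen-bridged dihydronaphthalene A1, formed as two bridgehead diastereomers that converge on aromatisation.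
- For: the route is convergent and the aryne is symmetric, so there is no regiochemical question. The side chain ends on the ring that becomes the quinone, only two methyl ethers remain, and no oxidant has to choose between two rings. On the arene end-game it is stronger than the chosen route.
- Against: the key step forms none of the bonds that make the target hard. Ring C and the stereocentre must already be present in A2, so the real problem becomes an enantioselective synthesis of a 1-heteroaryl-2,2-dimethylcyclobutanol. The obvious entry, a furyl organometallic adding to the hindered cyclobutanone, gives a racemate and has no dependable catalytic asymmetric version. Converting the oxygen bridge of A1 into a quinone also needs acid-mediated opening to a naphthol next to a tertiary silyl ether on a strained ring.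
- Comparison: the chosen route spends more steps on the arene, but in exchange sets C1' by a catalyst-controlled open-chain addition and closes ring C in a step that cannot touch C1'.

**Alternative 2: ketene plus alkene.** Ring C is disconnected at C1'–C2' and C3'–C4'. In the forward sense the ketene released from arylacetyl chloride A5 by an amine base, activated by an aluminium Lewis acid, adds to 2-methylpropene A6 to give cyclobutanone A4.
- For: the whole four-membered ring, including the congested C1'–C2' bond, is made in one step from trivial components with dependable regiochemistry. In ring-forming economy it is clearly stronger than the sulfone route, which needs seven steps from keto ester 7 to reach a cyclobutene.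
- Against: A4 carries its oxygen on C4', where none is wanted, and none on C1', and it is racemic at an enolisable centre. C1' would have to be oxygenated through a fully substituted cyclobutanone enolate under reagent control of the absolute configuration, which is uncertain for this enolate class. The ketone would then have to be deleted next to a tertiary carbinol, where α-hydroxycyclobutanones are prone to α-ketol rearrangement and ring contraction under the basic or acidic conditions of deoxygenation. The Lewis acid, the alkene and an electron-rich arene also invite Friedel–Crafts alkylation.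
- Comparison: the chosen route offers oxygen and configuration at C1' before the ring exists, and C3' and C4' arrive as unfunctionalised carbons with nothing to remove but the sulfonyl bridge.

**Alternative 3: cationic ring expansion with carboxylate capture.** The C2'–C3' and C1'–O bonds are disconnected. In the forward sense a Brønsted acid protonates the isopropenyl group of cyclopropane A8, a cyclopropane methylene shifts to the cationic carbon, and the resulting 1-arylcyclobutyl cation is captured by angelic acid 24 to give ester A7, which is identical with 26.
- For: this is by far the shortest route. It delivers 26 directly and dispenses with both the protecting group on the C1' oxygen and the hindered acylation; on step economy and on these two points it is stronger than the chosen route.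
- Against: the bond to oxygen is formed at a planar benzylic cation with no element that distinguishes its faces. Intermolecular capture under the control of a chiral counter-ion is not something that can be relied on here. The product, a tertiary ester next to an electron-rich arene, can re-ionise under the acid that formed it, so any kinetic selectivity would erode. The cation manifold also offers elimination and capture at the cyclopropylcarbinyl position, and acid isomerises the angelate.
- Comparison: the chosen route is much longer, but it fixes the absolute configuration in a precedented catalytic step and thereafter never generates a cation at C1'.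

Key step: step 10

**Remarks on the chemistry**
- The naphthazarin core of 29 is tautomeric. The form with the side chain on the quinone ring (as drawn) and the form with it on the benzenoid ring interconvert by fast proton transfer and are one compound.
- The descriptor at the carbinol carbon is S in 9, 10 and 15–20 and R in 11–14 and 21–29. These changes come only from changes in substituent priorities; no step breaks a bond to this carbon.
- Compounds 1, 5, 8 and 24 are taken as purchased.

## Route

Step 1
Reactants: 1 naphthazarin (5,8-dihydroxynaphthalene-1,4-dione)
Product: 3 1,4,5,8-tetramethoxynaphthalene, via naphthalene-1,4,5,8-tetrol 2 (not isolated)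
Conditions: Na2S2O4, NaOH, Bu4NBr, THF–H2O, rt, N2; then Me2SO4, rt to 40 °C
Reagents that add atoms: dimethyl sulfate, COS(=O)(=O)OC
Why: Dithionite reduces the quinone to the tetraphenol 2, whose tetra-anion is methylated four times under phase-transfer conditions (reductive methylation, Williamson ether synthesis); exclusion of air keeps the leuco form from reoxidising.

Step 2
Reactants: 3 1,4,5,8-tetramethoxynaphthalene
Product: 4 2-bromo-1,4,5,8-tetramethoxynaphthalene
Conditions: N-bromosuccinimide (1.0 equiv), CH2Cl2, 0 °C to rt, dark
Reagents that add atoms: N-bromosuccinimide, O=C1CCC(=O)N1Br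
Why: Electrophilic aromatic bromination; the four free positions are equivalent and each is ortho to a methoxy group, so one equivalent of the bromine donor at low temperature should stop at the monobromide.

Step 3
Reactants: 4 2-bromo-1,4,5,8-tetramethoxynaphthalene; 5 dimethyl oxalate
Product: 7 methyl 2-oxo-2-(1,4,5,8-tetramethoxynaphthalen-2-yl)acetate, via 2-lithio-1,4,5,8-tetramethoxynaphthalene 6 (not isolated)
Conditions: n-BuLi, THF, −78 °C; cannulated into 5 (3 equiv), THF, −78 °C; NH4Cl aq
Reagents that add atoms: none
Why: Bromine–lithium exchange is fast and regiospecific at −78 °C; inverse addition of 6 to excess diester gives a tetrahedral adduct that persists until the quench, so the keto ester is released only on work-up and is not attacked a second time (acylation of an aryllithium by an oxalate).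

Step 4
Reactants: 7 methyl 2-oxo-2-(1,4,5,8-tetramethoxynaphthalen-2-yl)acetate; 8 methyl trimethylsilyl dimethylketene acetal
Product: 10 dimethyl (2S)-2-hydroxy-3,3-dimethyl-2-(1,4,5,8-tetramethoxynaphthalen-2-yl)butanedioate, via trimethylsilyl ether of the aldol adduct 9 (not isolated)
Conditions: Cu(OTf)2 (10 mol %), (S,S)-2,2'-(propane-2,2-diyl)bis(4-tert-butyl-4,5-dihydrooxazole) (11 mol %), THF, −78 to −40 °C; then 1 M HCl, THF, 0 °C
Reagents that add atoms: none
Why: Catalytic enantioselective Mukaiyama aldol addition to an α-keto ester: the ketone and ester oxygens of 7 chelate divalent copper in the plane of the bis(oxazoline), a tert-butyl group covers the re face of the ketone, and 8 adds to the si face through an open transition state, which sets the carbinol carbon as S in 9 and 10, the sense that becomes R at C1' of the target. Silyl transfer gives 9 and dilute acid frees the carbinol; should the aryl group reverse the facial preference, the enantiomeric ligand is used.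

Step 5
Reactants: 10 dimethyl (2S)-2-hydroxy-3,3-dimethyl-2-(1,4,5,8-tetramethoxynaphthalen-2-yl)butanedioate
Product: 11 (2R)-3,3-dimethyl-2-(1,4,5,8-tetramethoxynaphthalen-2-yl)butane-1,2,4-triol
Conditions: LiAlH4, THF, 0 °C to reflux; H2O, NaOH aq
Reagents that add atoms: none
Why: Hydride reduction of the α-hydroxy ester and of the neopentyl ester to primary alcohols; the tertiary carbinol is held as an aluminium alkoxide, which should not undergo retro-aldol cleavage, and no bond to the stereocentre is broken.

Step 6
Reactants: 11 (2R)-3,3-dimethyl-2-(1,4,5,8-tetramethoxynaphthalen-2-yl)butane-1,2,4-triol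
Product: 12 (2R)-2-hydroxy-3,3-dimethyl-2-(1,4,5,8-tetramethoxynaphthalen-2-yl)butane-1,4-diyl dimethanesulfonate
Conditions: MsCl (2.2 equiv), Et3N, CH2Cl2, −20 to 0 °C
Reagents that add atoms: methanesulfonyl chloride, CS(=O)(=O)Cl
Why: Sulfonylation through the sulfene is fast at the two primary hydroxyls and negligible at the tertiary one, which lies between a quaternary carbon and the aryl group; any epoxide 13 formed on work-up is an intermediate of step 7 and does no harm.

Step 7
Reactants: 12 (2R)-2-hydroxy-3,3-dimethyl-2-(1,4,5,8-tetramethoxynaphthalen-2-yl)butane-1,4-diyl dimethanesulfonate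
Product: 15 (3S)-4,4-dimethyl-3-(1,4,5,8-tetramethoxynaphthalen-2-yl)thiolan-3-ol, via epoxy mesylate 13 (not isolated), via hydroxy thiolate 14 (not isolated)
Conditions: Na2S·9H2O (1.5 equiv), DMF, 0 to 60 °C
Reagents that add atoms: sodium sulfide, [Na+].[Na+].[S-2]
Why: Base closes the tertiary alkoxide onto the neighbouring mesylate (3-exo-tet) to give 13, hydrosulfide opens the epoxide at its methylene to give 14, and the thiolate displaces the remaining neopentyl mesylate in a 5-exo-tet closure favoured by the gem-dimethyl group (double nucleophilic substitution by a sulfide dianion). The C–O bond of the stereocentre is never broken, so the configuration is retained.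

Step 8
Reactants: 15 (3S)-4,4-dimethyl-3-(1,4,5,8-tetramethoxynaphthalen-2-yl)thiolan-3-ol
Product: 17 (3S)-3-hydroxy-4,4-dimethyl-3-(1,4,5,8-tetramethoxynaphthalen-2-yl)thiolane 1,1-dioxide, via sulfoxide 16 (not isolated)
Conditions: H2O2 (30 % aq, 3 equiv), (NH4)6Mo7O24·4H2O (5 mol %), EtOH, 0 °C to rt
Reagents that add atoms: hydrogen peroxide, OO
Why: Peroxomolybdate transfers oxygen to sulfur twice (sulfide oxidation by way of 16); sulfur is far more nucleophilic than the methoxy-substituted arene, and the near-neutral medium leaves the tertiary alcohol alone.

Step 9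
Reactants: 17 (3S)-3-hydroxy-4,4-dimethyl-3-(1,4,5,8-tetramethoxynaphthalen-2-yl)thiolane 1,1-dioxide
Product: 18 (3S)-4,4-dimethyl-3-(1,4,5,8-tetramethoxynaphthalen-2-yl)-3-(triethylsilyloxy)thiolane 1,1-dioxide
Conditions: Et3SiOTf, 2,6-lutidine, CH2Cl2, 0 °C to rt
Reagents that add atoms: triethylsilyl trifluoromethanesulfonate, CC[Si](CC)(CC)OS(=O)(=O)C(F)(F)F
Why: O-Silylation with a silyl triflate, which is electrophilic enough for the crowded tertiary hydroxyl; the hindered pyridine base is too weak to form the alkoxide, so the β-hydroxy sulfone cannot open by retro-aldol cleavage.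

Step 10
Reactants: 18 (3S)-4,4-dimethyl-3-(1,4,5,8-tetramethoxynaphthalen-2-yl)-3-(triethylsilyloxy)thiolane 1,1-dioxide
Product: 21 triethyl{[(1R)-4,4-dimethyl-1-(1,4,5,8-tetramethoxynaphthalen-2-yl)cyclobut-2-en-1-yl]oxy}silane, via alpha-bromo sulfone 19 (not isolated), via bicyclic episulfone 20 (not isolated)
Conditions: CBr2F2 (excess), KOH/Al2O3, t-BuOH–CH2Cl2, 0 to 10 °C; cold filtration, solution used at once
Reagents that add atoms: none
Why: Hydroxide on alumina reversibly deprotonates an α-methylene of the sulfone, and the carbanion takes bromine from CBr2F2 in a halophilic attack to give 19. Deprotonation at the other α-carbon is followed by intramolecular displacement of bromide, a 3-exo-tet closure (1,3-elimination) that forms the C3'–C4' bond and the bicyclic episulfone 20; cheletropic loss of SO2 from 20 leaves the ring-constrained cis double bond, so the five-membered sulfone has contracted to the cyclobutene. This is a Ramberg–Bäcklund reaction with in situ halogenation, and the closest known cases are contractions of α-halothiolane 1,1-dioxides with fully substituted β-carbons to cyclobutenes. No stereocentre is created; C1' bears no hydrogen, is not α to sulfur and keeps its configuration. The step needs chemoselectivity in three respects: bromination must be confined to the α-sulfonyl positions, which a bromine donor that reacts only with carbanions secures in the presence of the easily halogenated tetramethoxynaphthalene; 19 must not lose HBr to a sulfolene, which is excluded because both β-carbons (C1' and C2') are fully substituted; and the carbanion next to C1' must close faster than it expels triethylsilanolate, which low temperature and the poor leaving group favour. Both α-positions are methylenes, so either site of bromination leads to the same alkene. The silyl ether blocks retro-aldol cleavage of the β-oxygenated sulfone and the alkoxide-accelerated opening of the cyclobutene.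

Step 11
Reactants: 21 triethyl{[(1R)-4,4-dimethyl-1-(1,4,5,8-tetramethoxynaphthalen-2-yl)cyclobut-2-en-1-yl]oxy}silane
Product: 22 triethyl{[(1R)-2,2-dimethyl-1-(1,4,5,8-tetramethoxynaphthalen-2-yl)cyclobutyl]oxy}silane
Conditions: KO2CN=NCO2K (excess), AcOH, MeOH–CH2Cl2, 0 °C to rt
Reagents that add atoms: none
Why: Diimide reduction: two hydrogens are delivered suprafacially through a six-membered transition state to the strained cis double bond, whose strain relief offsets the two flanking quaternary carbons. The reagent touches neither the arene nor the benzylic C–O bond, and the cold, immediate reduction keeps 21 from opening thermally to a diene.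

Step 12
Reactants: 22 triethyl{[(1R)-2,2-dimethyl-1-(1,4,5,8-tetramethoxynaphthalen-2-yl)cyclobutyl]oxy}silane
Product: 23 (1R)-2,2-dimethyl-1-(1,4,5,8-tetramethoxynaphthalen-2-yl)cyclobutan-1-ol
Conditions: Bu4NF, THF, 0 to 40 °C
Reagents that add atoms: none
Why: Fluoride-induced desilylation driven by the Si–F bond; the tertiary alkoxide in the saturated ring has no electrocyclic or fragmentation pathway, and C1' is not involved.

Step 13
Reactants: 23 (1R)-2,2-dimethyl-1-(1,4,5,8-tetramethoxynaphthalen-2-yl)cyclobutan-1-ol; 24 angelic acid
Product: 26 (1R)-2,2-dimethyl-1-(1,4,5,8-tetramethoxynaphthalen-2-yl)cyclobutyl (2Z)-2-methylbut-2-enoate, via angelic 2,4,6-trichlorobenzoic anhydride 25 (not isolated)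
Conditions: 24, 2,4,6-Cl3C6H2COCl, Et3N, THF, 0 °C to rt; added to 23, LiN(SiMe3)2 (1.05 equiv), THF, −78 to 0 °C
Reagents that add atoms: none
Why: The lithium alkoxide of 23 attacks the angeloyl carbonyl of 25, the aroyl carbonyl being shielded by its two ortho chlorine atoms (Yamaguchi-type esterification through a preformed alkoxide). With no nucleophilic acyl-transfer catalyst and at low temperature the Z double bond should not isomerise, and the C1'–O bond is not broken.

Step 14
Reactants: 26 (1R)-2,2-dimethyl-1-(1,4,5,8-tetramethoxynaphthalen-2-yl)cyclobutyl (2Z)-2-methylbut-2-enoate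
Product: 29 (1R)-1-(5,8-dihydroxy-1,4-dioxo-1,4-dihydronaphthalen-2-yl)-2,2-dimethylcyclobutyl (2Z)-2-methylbut-2-enoate, via 2-substituted 5,8-dimethoxy-1,4-naphthoquinone 27 (not isolated), via 6-substituted 5,8-dimethoxy-1,4-naphthoquinone 28 (not isolated)
Conditions: (NH4)2Ce(NO3)6 (2.5 equiv), MeCN–H2O, 0 °C; extraction, crude dried; BCl3, CH2Cl2, −78 to −20 °C; H2O
Reagents that add atoms: water, O
Why: Tetravalent cerium oxidises the arene to its radical cation, water adds at two para methoxy-bearing carbons and methanol is lost, giving the quinone on either ring (27 and 28; oxidative demethylation). BCl3 then binds between each quinone carbonyl and its peri methoxy oxygen and chloride removes the methyl group (chelation-assisted ether cleavage); hydrolysis of the boron chelates gives the same naphthazarin 29 from both regioisomers, and neither the stereocentre nor the ester takes part.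

## Compound list

1 | naphthazarin (5,8-dihydroxynaphthalene-1,4-dione) | O=C1C=CC(=O)c2c(O)ccc(O)c12 | starting material
2 | naphthalene-1,4,5,8-tetrol | Oc1ccc(O)c2c(O)ccc(O)c12 | intermediate
3 | 1,4,5,8-tetramethoxynaphthalene | COc1ccc(OC)c2c(OC)ccc(OC)c12 | intermediate
4 | 2-bromo-1,4,5,8-tetramethoxynaphthalene | COc1ccc(OC)c2c(OC)c(Br)cc(OC)c12 | intermediate
5 | dimethyl oxalate | COC(=O)C(=O)OC | starting material
6 | 2-lithio-1,4,5,8-tetramethoxynaphthalene | [Li]c1cc(OC)c2c(OC)ccc(OC)c2c1OC | intermediate
7 | methyl 2-oxo-2-(1,4,5,8-tetramethoxynaphthalen-2-yl)acetate | COC(=O)C(=O)c1cc(OC)c2c(OC)ccc(OC)c2c1OC | intermediate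
8 | methyl trimethylsilyl dimethylketene acetal (1-methoxy-2-methyl-1-(trimethylsilyloxy)prop-1-ene) | COC(O[Si](C)(C)C)=C(C)C | starting material
9 | dimethyl (2S)-3,3-dimethyl-2-(1,4,5,8-tetramethoxynaphthalen-2-yl)-2-(trimethylsilyloxy)butanedioate | C[Si](C)(C)O[C@](C(C)(C)C(=O)OC)(c1cc(OC)c2c(OC)ccc(OC)c2c1OC)C(=O)OC | intermediate
10 | dimethyl (2S)-2-hydroxy-3,3-dimethyl-2-(1,4,5,8-tetramethoxynaphthalen-2-yl)butanedioate | O[C@](C(C)(C)C(=O)OC)(c1cc(OC)c2c(OC)ccc(OC)c2c1OC)C(=O)OC | intermediate
11 | (2R)-3,3-dimethyl-2-(1,4,5,8-tetramethoxynaphthalen-2-yl)butane-1,2,4-triol | O[C@](C(C)(C)CO)(c1cc(OC)c2c(OC)ccc(OC)c2c1OC)CO | intermediate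
12 | (2R)-2-hydroxy-3,3-dimethyl-2-(1,4,5,8-tetramethoxynaphthalen-2-yl)butane-1,4-diyl dimethanesulfonate | O[C@](C(C)(C)COS(C)(=O)=O)(c1cc(OC)c2c(OC)ccc(OC)c2c1OC)COS(C)(=O)=O | intermediate
13 | 2-methyl-2-[(2R)-2-(1,4,5,8-tetramethoxynaphthalen-2-yl)oxiran-2-yl]propyl methanesulfonate | O1C[C@]1(c2cc(OC)c3c(OC)ccc(OC)c3c2OC)C(C)(C)COS(C)(=O)=O | intermediate
14 | (3R)-3-hydroxy-2,2-dimethyl-4-sulfanyl-3-(1,4,5,8-tetramethoxynaphthalen-2-yl)butyl methanesulfonate (present as its sodium thiolate) | O[C@](C(C)(C)COS(C)(=O)=O)(c1cc(OC)c2c(OC)ccc(OC)c2c1OC)CS | intermediate
15 | (3S)-4,4-dimethyl-3-(1,4,5,8-tetramethoxynaphthalen-2-yl)thiolan-3-ol | O[C@]1(c2cc(OC)c3c(OC)ccc(OC)c3c2OC)CSCC1(C)C | intermediate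
16 | (3S)-3-hydroxy-4,4-dimethyl-3-(1,4,5,8-tetramethoxynaphthalen-2-yl)thiolane 1-oxide (both epimers at sulfur) | O[C@]1(c2cc(OC)c3c(OC)ccc(OC)c3c2OC)CS(=O)CC1(C)C | intermediate
17 | (3S)-3-hydroxy-4,4-dimethyl-3-(1,4,5,8-tetramethoxynaphthalen-2-yl)thiolane 1,1-dioxide | O[C@]1(c2cc(OC)c3c(OC)ccc(OC)c3c2OC)CS(=O)(=O)CC1(C)C | intermediate
18 | (3S)-4,4-dimethyl-3-(1,4,5,8-tetramethoxynaphthalen-2-yl)-3-(triethylsilyloxy)thiolane 1,1-dioxide | CC[Si](CC)(CC)O[C@]1(c2cc(OC)c3c(OC)ccc(OC)c3c2OC)CS(=O)(=O)CC1(C)C | intermediate
19 | (4S)-2-bromo-3,3-dimethyl-4-(1,4,5,8-tetramethoxynaphthalen-2-yl)-4-(triethylsilyloxy)thiolane 1,1-dioxide (either epimer at C2; the isomer brominated at the other α-carbon behaves the same) | CC[Si](CC)(CC)O[C@]1(c2cc(OC)c3c(OC)ccc(OC)c3c2OC)CS(=O)(=O)C(Br)C1(C)C | intermediate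
20 | (2S)-3,3-dimethyl-2-(1,4,5,8-tetramethoxynaphthalen-2-yl)-2-(triethylsilyloxy)-5-thiabicyclo[2.1.0]pentane 5,5-dioxide | CC[Si](CC)(CC)O[C@]1(c2cc(OC)c3c(OC)ccc(OC)c3c2OC)C2C(S2(=O)=O)C1(C)C | intermediate
21 | triethyl{[(1R)-4,4-dimethyl-1-(1,4,5,8-tetramethoxynaphthalen-2-yl)cyclobut-2-en-1-yl]oxy}silane | CC[Si](CC)(CC)O[C@]1(c2cc(OC)c3c(OC)ccc(OC)c3c2OC)C=CC1(C)C | intermediate
22 | triethyl{[(1R)-2,2-dimethyl-1-(1,4,5,8-tetramethoxynaphthalen-2-yl)cyclobutyl]oxy}silane | CC[Si](CC)(CC)O[C@]1(c2cc(OC)c3c(OC)ccc(OC)c3c2OC)CCC1(C)C | intermediate
23 | (1R)-2,2-dimethyl-1-(1,4,5,8-tetramethoxynaphthalen-2-yl)cyclobutan-1-ol | O[C@]1(c2cc(OC)c3c(OC)ccc(OC)c3c2OC)CCC1(C)C | intermediate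
24 | angelic acid ((2Z)-2-methylbut-2-enoic acid) | C/C=C(/C)C(=O)O | starting material
25 | (2Z)-2-methylbut-2-enoic 2,4,6-trichlorobenzoic anhydride | C/C=C(/C)C(=O)OC(=O)c1c(Cl)cc(Cl)cc1Cl | intermediate
26 | (1R)-2,2-dimethyl-1-(1,4,5,8-tetramethoxynaphthalen-2-yl)cyclobutyl (2Z)-2-methylbut-2-enoate | C/C=C(/C)C(=O)O[C@]1(c2cc(OC)c3c(OC)ccc(OC)c3c2OC)CCC1(C)C | intermediate
27 | (1R)-1-(5,8-dimethoxy-1,4-dioxo-1,4-dihydronaphthalen-2-yl)-2,2-dimethylcyclobutyl (2Z)-2-methylbut-2-enoate | C/C=C(/C)C(=O)O[C@]1(C2=CC(=O)c3c(OC)ccc(OC)c3C2=O)CCC1(C)C | intermediate
28 | (1R)-1-(1,4-dimethoxy-5,8-dioxo-5,8-dihydronaphthalen-2-yl)-2,2-dimethylcyclobutyl (2Z)-2-methylbut-2-enoate | C/C=C(/C)C(=O)O[C@]1(c2cc(OC)c3C(=O)C=CC(=O)c3c2OC)CCC1(C)C | intermediate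
29 | (1R)-1-(5,8-dihydroxy-1,4-dioxo-1,4-dihydronaphthalen-2-yl)-2,2-dimethylcyclobutyl (2Z)-2-methylbut-2-enoate (CNP0326301.1) | C/C=C(/C)C(=O)O[C@]1(C2=CC(=O)c3c(O)ccc(O)c3C2=O)CCC1(C)C | target

## Step count and least certain steps

Total: 14 steps; the last is a telescoped two-operation step. Longest linear sequence: 14 steps, from 1 to 29; angelic acid 24 enters at step 13.

**Step 10 (key step).** The most likely failure is β-elimination of triethylsilanolate from the carbanion at the methylene next to C1', which would give an achiral sulfolene and erase the stereocentre. Over-bromination is the second concern, because closure to the strained bicyclic episulfone is slower than in larger rings. Loss of the silyl group to hydroxide would open retro-aldol cleavage.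
Fallback: it sets out from thiolane 15 and installs the halogen without any sulfonyl carbanion. Silylation of 15 (Et3SiOTf, 2,6-lutidine) should give the sulfide silyl ether F1. N-Chlorosuccinimide in CCl4 at 0 °C reacts first at sulfur and, through the chlorosulfonium salt (Pummerer-type α-chlorination), should give the α-chloro sulfide F2. This is oxidised without purification by 3-chloroperbenzoic acid (NaHCO3, CH2Cl2, −20 to 0 °C) to the α-chloro sulfone F3. KOC(CH3)3 in THF at −78 °C then effects the contraction, and the route is rejoined at cyclobutene 21. The hydrogens next to C1' are the more acidic ones in the chlorosulfonium salt, so chlorine is expected there. The closing carbanion is then the one next to C2', which has no leaving group in its β-position; the other regioisomer would contract to the same alkene.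

**Step 4.** Poor facial selectivity or slow turnover is possible. The ortho methoxy group can compete with the ester for copper and distort the chelate, and a tetrasubstituted nucleophile has to add to an aryl ketone.
Fallback: it replaces catalyst control by an auxiliary, sets out from keto ester 7 and returns at triol 11. Saponification of 7 (LiOH, THF–H2O) gives the keto acid F4. Esterification with (1R,2S,5R)-8-phenylmenthol (dicyclohexylcarbodiimide, 4-dimethylaminopyridine, CH2Cl2) gives the 8-phenylmenthyl keto ester F5. The lithium enolate of methyl 2-methylpropanoate (LiN(i-Pr)2, THF, −78 °C) should add to the ketone face not covered by the phenyl ring that stacks over the dicarbonyl unit. On the usual chelate model this is the si face and gives the mixed diester F6, whose diastereomers are separable, so the selectivity need not be complete. LiAlH4 then reduces both esters, releases the auxiliary and gives 11.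

**Step 7.** Grob-type fragmentation of the tertiary alkoxide with loss of the 1,3-related mesylate may compete. Intermolecular sulfide bridging is also possible if the closure at the neopentyl carbon is slow.
Fallback: it sets out from dimesylate 12, brings sulfur in as a monofunctional nucleophile and returns at thiolane 15. K2CO3 in MeOH at 0 °C closes the epoxide 13, which is now isolated. KSC(O)CH3 in DMF at rt opens it at the methylene to give the hydroxy thioacetate F7. K2CO3 in degassed MeOH cleaves the thioester, and the thiolate closes onto the neopentyl mesylate under conditions too weakly basic to form the tertiary alkoxide.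

**Step 13.** Acylation of the very hindered tertiary alkoxide may be incomplete, and more forcing conditions would risk Z to E isomerisation.
Fallback: it makes the double bond after the ester, sets out from cyclobutanol 23 and returns at ester 26. The lithium alkoxide of 23 is acylated with 2-[bis(2,2,2-trifluoroethoxy)phosphoryl]propanoyl chloride, which can react through its ketene and so tolerates hindrance, to give the phosphonate ester F8. A Still–Gennari olefination of F8 with acetaldehyde (KN(SiMe3)2, 18-crown-6, THF, −78 °C) should then give the Z-trisubstituted ester 26 under kinetic control.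

**Step 14.** Under the Lewis acid the tertiary ester may ionise, chloride may add to the unsubstituted quinone double bond of 28, or the Z ester may isomerise. Over-oxidation by the cerium reagent is a lesser concern.
Fallback: it removes the last two methyl groups by oxidation instead of Lewis acid, sets out from the crude mixture of 27 and 28 and returns at 29. AgO with 6 M HNO3 in acetone at rt for a few minutes should oxidise the dimethoxy ring of either regioisomer to the same diquinone F9. Mild reduction with aqueous Na2S2O4 then gives 29.

## Further compounds

F1 | step 10 | triethyl{[(3S)-4,4-dimethyl-3-(1,4,5,8-tetramethoxynaphthalen-2-yl)thiolan-3-yl]oxy}silane | CC[Si](CC)(CC)O[C@]1(c2cc(OC)c3c(OC)ccc(OC)c3c2OC)CSCC1(C)C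
F2 | step 10 | {[(3S)-2-chloro-4,4-dimethyl-3-(1,4,5,8-tetramethoxynaphthalen-2-yl)thiolan-3-yl]oxy}triethylsilane (epimers at C2) | CC[Si](CC)(CC)O[C@]1(c2cc(OC)c3c(OC)ccc(OC)c3c2OC)C(Cl)SCC1(C)C
F3 | step 10 | (3S)-2-chloro-4,4-dimethyl-3-(1,4,5,8-tetramethoxynaphthalen-2-yl)-3-(triethylsilyloxy)thiolane 1,1-dioxide (epimers at C2) | CC[Si](CC)(CC)O[C@]1(c2cc(OC)c3c(OC)ccc(OC)c3c2OC)C(Cl)S(=O)(=O)CC1(C)C
F4 | step 4 | 2-oxo-2-(1,4,5,8-tetramethoxynaphthalen-2-yl)acetic acid | OC(=O)C(=O)c1cc(OC)c2c(OC)ccc(OC)c2c1OC
F5 | step 4 | (1R,2S,5R)-5-methyl-2-(2-phenylpropan-2-yl)cyclohexyl 2-oxo-2-(1,4,5,8-tetramethoxynaphthalen-2-yl)acetate | CC(C)(c1ccccc1)[C@@H]1CC[C@@H](C)C[C@H]1OC(=O)C(=O)c1cc(OC)c2c(OC)ccc(OC)c2c1OC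
F6 | step 4 | 4-methyl 1-[(1R,2S,5R)-5-methyl-2-(2-phenylpropan-2-yl)cyclohexyl] (2S)-2-hydroxy-3,3-dimethyl-2-(1,4,5,8-tetramethoxynaphthalen-2-yl)butanedioate | O[C@](C(C)(C)C(=O)OC)(c1cc(OC)c2c(OC)ccc(OC)c2c1OC)C(=O)O[C@@H]1C[C@H](C)CC[C@H]1C(C)(C)c1ccccc1
F7 | step 7 | S-[(2R)-2-hydroxy-4-(methanesulfonyloxy)-3,3-dimethyl-2-(1,4,5,8-tetramethoxynaphthalen-2-yl)butyl] ethanethioate | O[C@](C(C)(C)COS(C)(=O)=O)(c1cc(OC)c2c(OC)ccc(OC)c2c1OC)CSC(C)=O
F8 | step 13 | (1R)-2,2-dimethyl-1-(1,4,5,8-tetramethoxynaphthalen-2-yl)cyclobutyl 2-[bis(2,2,2-trifluoroethoxy)phosphoryl]propanoate (epimers at the phosphonate α-carbon) | CC(C(=O)O[C@]1(c2cc(OC)c3c(OC)ccc(OC)c3c2OC)CCC1(C)C)P(=O)(OCC(F)(F)F)OCC(F)(F)F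
F9 | step 14 | (1R)-2,2-dimethyl-1-(1,4,5,8-tetraoxo-1,4,5,8-tetrahydronaphthalen-2-yl)cyclobutyl (2Z)-2-methylbut-2-enoate | C/C=C(/C)C(=O)O[C@]1(C2=CC(=O)C3=C(C2=O)C(=O)C=CC3=O)CCC1(C)C
A1 | alternative 1 | 2-[(1R)-2,2-dimethyl-1-(triethylsilyloxy)cyclobutyl]-5,8-dimethoxy-1,4-dihydro-1,4-epoxynaphthalene (both bridgehead diastereomers) | CC[Si](CC)(CC)O[C@]1(C2=CC3OC2c2c(OC)ccc(OC)c23)CCC1(C)C
A2 | alternative 1 | triethyl{[(1R)-1-(furan-3-yl)-2,2-dimethylcyclobutyl]oxy}silane | CC[Si](CC)(CC)O[C@]1(c2ccoc2)CCC1(C)C
A3 | alternative 1 | 2-bromo-1,4-dimethoxybenzene | COc1ccc(OC)c(Br)c1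
A4 | alternative 2 | 3,3-dimethyl-2-(1,4,5,8-tetramethoxynaphthalen-2-yl)cyclobutan-1-one (racemic) | COc1ccc(OC)c2c(OC)c(C3C(=O)CC3(C)C)cc(OC)c12
A5 | alternative 2 | (1,4,5,8-tetramethoxynaphthalen-2-yl)acetyl chloride | COc1ccc(OC)c2c(OC)c(CC(Cl)=O)cc(OC)c12
A6 | alternative 2 | 2-methylpropene | CC(C)=C
A7 | alternative 3 | (1R)-2,2-dimethyl-1-(1,4,5,8-tetramethoxynaphthalen-2-yl)cyclobutyl (2Z)-2-methylbut-2-enoate | C/C=C(/C)C(=O)O[C@]1(c2cc(OC)c3c(OC)ccc(OC)c3c2OC)CCC1(C)C
A8 | alternative 3 | 1,4,5,8-tetramethoxy-2-[1-(prop-1-en-2-yl)cyclopropyl]naphthalene | CC(=C)C1(CC1)c1cc(OC)c2c(OC)ccc(OC)c2c1OC
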